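A direct plan would make the diaryl ether first, by SNAr of the mono-carbamoylated hydroquinone A1 on 4-fluorobenzaldehyde A2 to give aldehyde A3. It would then arm ring A of unit 1 as the ortho-silylaryl triflate A4, close ring C of unit 1 by aryne insertion into the arylpropiolic acid A5 to reach flavone aldehyde A6, and finally grow unit 2 on that aldehyde by aldol condensation and oxidative cyclisation before deprotection.
Its weakest points would be three:
(i) The run from A3 to A4 (acetal, directed lithiation and silylation, carbamate cleavage, triflation) would form no bond of the target and serve only to prepare the aryne.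
(ii) The aryne annulation would leave to chance the site of carboxylate attack on an unsymmetrical aryne, acyl shift against simple protonation, and 6-endo against 5-exo closure, all at high dilution, at 125 °C and with the costly A4 in excess.
(iii) The hydroxide-mediated chalcone condensation on A6 would expose the base-labile pyranone of the most advanced intermediate to ring opening, and a 130 °C oxidation on the same precious material would follow.

Plan of the new route
The retrosynthesis cuts the interflavone ether first, at O6–C4' (oxygen on C6 of ring A of unit 1, carbon C4' of ring B of unit 2), into two complete flavone monomers, and then each pyranone at O1–C2 and C2–C3.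
Forward, ring C of unit 1 and ring C of unit 2 arise separately, each from an acetophenone, and the ether bridge is the last skeletal bond, as in the presumed biosynthesis from two apigenin-type monomers.
Feature used: in ring A of unit 1 the bridging oxygen on C6 is para to O1 on C8a and lies between the C5 and C7 oxygens, so ring A is 2,6-dimethoxyhydroquinone. One C-acetylation tells its two hydroxyls apart: the chelated one becomes O1, the other stays free as O6.
C4' of unit 2 is para to C1' and conjugated through C2=C3 with C4=O, so it is an unhindered, electron-poor aryl iodide that suits the hindered, electron-rich phenoxide.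
No directing or masking groups are needed on ring A, no aryne is generated, and no ring is built on material that already carries a flavone; each coupling partner has about half the atoms of the product.
Key step: step 8

Remark: unit 1 is the flavone that carries the C7 methoxy group and the ether oxygen on C6, and unit 2 is the flavone linked through C4' of its ring B. The target has no stereocentre, and the racemic centres of two transient intermediates are erased in the step that forms them.

Step 1
Reactants: 1 2,6-dimethoxy-1,4-benzoquinone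
Product: 2 2,6-dimethoxybenzene-1,4-diol
Conditions: Na2S2O4, H2O/EtOAc, rt, Ar
Reagents that add atoms: none
Why: Dithionite reduction of a benzoquinone to its hydroquinone is fast in a two-phase medium, leaves the methyl ethers alone, and argon keeps the electron-rich product from reoxidising.

Step 2
Reactants: 2 2,6-dimethoxybenzene-1,4-diol
Product: 3 1-(3,6-dihydroxy-2,4-dimethoxyphenyl)ethanone
Conditions: AcOH, BF3·OEt2, 90 °C, Ar; then aqueous NaOAc
Reagents that add atoms: acetic acid, CC(=O)O
Why: Friedel–Crafts C-acetylation (through O-acetylation and BF3-promoted Fries shift) can only occur at the two ring carbons that are equivalent by symmetry and stops after one acyl group because the ketone deactivates the ring, and it tells the two hydroxyls apart, since the one ortho to the acetyl group is chelated and will become O1 while the one between the methoxy groups stays free to become the ether oxygen on C6.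

Step 3
Reactants: 3 1-(3,6-dihydroxy-2,4-dimethoxyphenyl)ethanone; 4 4-(propan-2-yloxy)benzoyl chloride
Product: 6 1-(3,6-dihydroxy-2,4-dimethoxyphenyl)-3-[4-(propan-2-yloxy)phenyl]propane-1,3-dione, via trilithium enolate bisphenoxide 5 (not isolated)
Conditions: LiN(SiMe3)2 (4.2 equiv), THF, −78 to −10 °C; 4 (1.0 equiv), −78 °C to rt; then 1 M HCl; crude product carried on
Reagents that add atoms: none
Why: In this Claisen-type C-aroylation of a lithium polyanion, excess amide base holds both phenols as poorly nucleophilic lithium phenoxides while the ketone enolate takes up the single equivalent of acid chloride, and the fourth equivalent of base stores the 1,3-diketone as its enolate, so the air-sensitive hydroquinone pattern meets neither a protecting group nor an oxidant.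

Step 4
Reactants: 6 1-(3,6-dihydroxy-2,4-dimethoxyphenyl)-3-[4-(propan-2-yloxy)phenyl]propane-1,3-dione
Product: 7 6-hydroxy-5,7-dimethoxy-2-[4-(propan-2-yloxy)phenyl]-4H-chromen-4-one
Conditions: AcOH, H2SO4 (0.5 vol %), 95 °C, Ar
Reagents that add atoms: none
Why: Acid-catalysed cyclodehydration of a 1-(2-hydroxyaryl)-1,3-diketone (hemiketal formation at the aryl ketone carbon, then loss of water) closes ring C of unit 1 through the only hydroxyl that is ortho to the acyl group, the hydroxyl between the methoxy groups is meta to it and stays free, and aryl isopropyl and methyl ethers tolerate the dilute acid.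

Step 5
Reactants: 8 2',4',6'-trihydroxyacetophenone
Product: 9 1-[2-hydroxy-4,6-di(propan-2-yloxy)phenyl]ethanone
Conditions: 2-bromopropane (2.3 equiv), K2CO3, DMF, 60 °C
Reagents that add atoms: 2-bromopropane, CC(C)Br
Why: Williamson etherification with a secondary bromide stops at the diether because the third hydroxyl is hydrogen-bonded to the acetyl carbonyl and is the least nucleophilic.

Step 6
Reactants: 9 1-[2-hydroxy-4,6-di(propan-2-yloxy)phenyl]ethanone; 10 4-iodobenzaldehyde
Product: 12 (E)-1-[2-hydroxy-4,6-di(propan-2-yloxy)phenyl]-3-(4-iodophenyl)prop-2-en-1-one, via aldol adduct 11 (not isolated)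
Conditions: KOH (50% aqueous), EtOH, rt; then dilute HCl
Reagents that add atoms: none
Why: Claisen–Schmidt condensation (aldol addition, then E1cB dehydration) of the methyl ketone with a non-enolisable aldehyde gives the conjugated enone, E by thermodynamic control, and the aryl iodide and the isopropyl ethers are inert to hydroxide at room temperature.

Step 7
Reactants: 12 (E)-1-[2-hydroxy-4,6-di(propan-2-yloxy)phenyl]-3-(4-iodophenyl)prop-2-en-1-one
Product: 14 2-(4-iodophenyl)-5,7-di(propan-2-yloxy)-4H-chromen-4-one, via flavanone 13 (not isolated)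
Conditions: I2 (10 mol %), DMSO, 130 °C
Reagents that add atoms: none
Why: The iodine-catalysed oxidative cyclisation of a 2'-hydroxychalcone (oxa-Michael closure to the racemic flavanone, α-iodination, loss of HI, DMSO as terminal oxidant) closes ring C of unit 2 without touching the C–I bond, and the flavanone stereocentre is erased on aromatisation.

Step 8
Reactants: 7 6-hydroxy-5,7-dimethoxy-2-[4-(propan-2-yloxy)phenyl]-4H-chromen-4-one (1.2 equiv); 14 2-(4-iodophenyl)-5,7-di(propan-2-yloxy)-4H-chromen-4-one
Product: 15 6-{4-[4-oxo-5,7-di(propan-2-yloxy)-4H-chromen-2-yl]phenoxy}-5,7-dimethoxy-2-[4-(propan-2-yloxy)phenyl]-4H-chromen-4-one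
Conditions: CuI (10 mol %), picolinic acid (20 mol %), K3PO4 (2 equiv), DMSO, 90 °C, Ar
Reagents that add atoms: none
Why: K3PO4 deprotonates the one free hydroxyl of 7 (O6), the phenoxide binds picolinate-ligated monovalent copper, oxidative addition of the C4'–I bond of 14 gives a trivalent copper aryl phenoxide, and reductive elimination forms the O6–C4' bond. The closest known reaction type is the CuI/picolinic acid Ullmann-type coupling of phenols bearing two ortho substituents with aryl iodides in DMSO. No ring is closed and no stereocentre is created, the step joins two finished flavones. The selectivity needed is cross-coupling without homo-coupling or oligomerisation, and the partners secure it: 7 has one nucleophilic oxygen and no halogen, 14 has one C–I bond and no free hydroxyl. The polarity fits the structure: the phenoxide is electron-rich but flanked by the C5 and C7 methoxy groups, whereas C4' is unhindered and electron-poor because it is para to C1' and conjugated through C2=C3 with C4=O, which eases oxidative addition and offsets the bulk of the nucleophile. Both C5 oxygens are alkylated, so no 5-hydroxy-4-keto chelate can sequester copper, and anhydrous phosphate, unlike hydroxide, does not open the pyranone rings.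

Step 9
Reactants: 15 6-{4-[4-oxo-5,7-di(propan-2-yloxy)-4H-chromen-2-yl]phenoxy}-5,7-dimethoxy-2-[4-(propan-2-yloxy)phenyl]-4H-chromen-4-one
Product: 16 isocryptomerin
Conditions: BCl3 (12 equiv), CH2Cl2, −78 °C to rt; then MeOH, 1 M HCl
Reagents that add atoms: none
Why: In this Lewis-acid ether cleavage BCl3 removes the three isopropyl groups through the stabilised secondary cation and chloride and removes the C5 methyl ether of unit 1 through a six-membered boron chelate with C4=O, whereas the C7 methyl ether, which can neither chelate nor ionise, and the diaryl ether stay intact.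

**Compound list**
1 | 2,6-dimethoxy-1,4-benzoquinone | COC1=CC(=O)C=C(OC)C1=O | starting material
2 | 2,6-dimethoxybenzene-1,4-diol | COc1cc(O)cc(OC)c1O | intermediate
3 | 1-(3,6-dihydroxy-2,4-dimethoxyphenyl)ethanone | CC(=O)c1c(O)cc(OC)c(O)c1OC | intermediate
4 | 4-(propan-2-yloxy)benzoyl chloride | CC(C)Oc1ccc(cc1)C(Cl)=O | starting material
5 | trilithium enolate bisphenoxide of ketone 3 | [Li+].[Li+].[Li+].[O-]C(=C)c1c([O-])cc(OC)c([O-])c1OC | intermediate
6 | 1-(3,6-dihydroxy-2,4-dimethoxyphenyl)-3-[4-(propan-2-yloxy)phenyl]propane-1,3-dione | CC(C)Oc1ccc(cc1)C(=O)CC(=O)c1c(O)cc(OC)c(O)c1OC | intermediate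
7 | 6-hydroxy-5,7-dimethoxy-2-[4-(propan-2-yloxy)phenyl]-4H-chromen-4-one (monomer 1) | COc1cc2oc(-c3ccc(OC(C)C)cc3)cc(=O)c2c(OC)c1O | intermediate
8 | 2',4',6'-trihydroxyacetophenone | CC(=O)c1c(O)cc(O)cc1O | starting material
9 | 1-[2-hydroxy-4,6-di(propan-2-yloxy)phenyl]ethanone | CC(=O)c1c(O)cc(OC(C)C)cc1OC(C)C | intermediate
10 | 4-iodobenzaldehyde | O=Cc1ccc(I)cc1 | starting material
11 | 3-hydroxy-1-[2-hydroxy-4,6-di(propan-2-yloxy)phenyl]-3-(4-iodophenyl)propan-1-one (racemic aldol adduct) | CC(C)Oc1cc(O)c(C(=O)CC(O)c2ccc(I)cc2)c(OC(C)C)c1 | intermediate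
12 | (E)-1-[2-hydroxy-4,6-di(propan-2-yloxy)phenyl]-3-(4-iodophenyl)prop-2-en-1-one | CC(C)Oc1cc(O)c(C(=O)/C=C/c2ccc(I)cc2)c(OC(C)C)c1 | intermediate
13 | 2-(4-iodophenyl)-5,7-di(propan-2-yloxy)-2,3-dihydro-4H-chromen-4-one (racemic flavanone) | CC(C)Oc1cc2OC(CC(=O)c2c(OC(C)C)c1)c1ccc(I)cc1 | intermediate
14 | 2-(4-iodophenyl)-5,7-di(propan-2-yloxy)-4H-chromen-4-one (monomer 2) | CC(C)Oc1cc2oc(-c3ccc(I)cc3)cc(=O)c2c(OC(C)C)c1 | intermediate
15 | 6-{4-[4-oxo-5,7-di(propan-2-yloxy)-4H-chromen-2-yl]phenoxy}-5,7-dimethoxy-2-[4-(propan-2-yloxy)phenyl]-4H-chromen-4-one | COc1cc2oc(-c3ccc(OC(C)C)cc3)cc(=O)c2c(OC)c1Oc1ccc(-c2cc(=O)c3c(OC(C)C)cc(OC(C)C)cc3o2)cc1 | intermediate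
16 | isocryptomerin, 6-[4-(5,7-dihydroxy-4-oxo-4H-chromen-2-yl)phenoxy]-5-hydroxy-2-(4-hydroxyphenyl)-7-methoxy-4H-chromen-4-one | COc1cc2oc(-c3ccc(O)cc3)cc(=O)c2c(O)c1Oc1ccc(-c2cc(=O)c3c(O)cc(O)cc3o2)cc1 | target

Total steps: 9. Longest linear sequence: 6 (steps 1, 2, 3, 4, 8, 9); the second branch (steps 5, 6, 7) joins at step 8.

Steps most likely to fail

Step 8. C–O bond formation at the doubly ortho-substituted phenoxide may be slow, so that reduction of the C–I bond or base-induced opening of a pyranone ring could win. The coupling would then be changed from the aryl halide mode to an oxidative one that runs at room temperature without strong base and is known to accept phenols with two ortho substituents. Setting out from 14, Miyaura borylation (B2pin2, PdCl2(dppf), KOAc, dioxane, 85 °C) would give 2-[4-(4,4,5,5-tetramethyl-1,3,2-dioxaborolan-2-yl)phenyl]-5,7-di(propan-2-yloxy)-4H-chromen-4-one F1. Periodate cleavage of the pinacol ester (NaIO4, NH4OAc, acetone/H2O, rt) would give {4-[4-oxo-5,7-di(propan-2-yloxy)-4H-chromen-2-yl]phenyl}boronic acid F2. Chan–Lam–Evans coupling of this acid with 7 (Cu(OAc)2, pyridine, 4 Å molecular sieves, CH2Cl2, air, rt) would come back to the route at 15.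

Step 3. O-aroylation of the unchelated lithium phenoxide, or poor solubility of the polyanion, may leave esters and unchanged ketone. The free hydroxyl would then be masked and ring C of unit 1 closed by the chalcone route, which replaces steps 3 and 4. Setting out from 3, benzylation of the only unchelated hydroxyl (BnBr, K2CO3, acetone, reflux) would give 1-[3-(benzyloxy)-6-hydroxy-2,4-dimethoxyphenyl]ethanone F3. Claisen–Schmidt condensation with 4-(propan-2-yloxy)benzaldehyde (KOH, EtOH, rt, Ar) would give (E)-1-[3-(benzyloxy)-6-hydroxy-2,4-dimethoxyphenyl]-3-[4-(propan-2-yloxy)phenyl]prop-2-en-1-one F4. Oxidative cyclisation (I2 10 mol %, DMSO, 130 °C) would give 6-(benzyloxy)-5,7-dimethoxy-2-[4-(propan-2-yloxy)phenyl]-4H-chromen-4-one F5, and hydrogenolysis (H2, Pd/C, EtOAc/THF, rt) would come back to the route at 7.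

Step 9. Cleavage of the C5 methyl ether may stall once boron is bound at many basic sites, or forcing may slowly remove the C7 methyl ether. The two kinds of ether would then be removed in two operations by two mechanisms. Setting out from 15, MgI2·OEt2 (toluene/Et2O, 80 °C) would cleave the C5 methyl ether of unit 1 alone: magnesium is chelated between O5 and C4=O, and iodide attacks the methyl carbon in an SN2 step that the secondary isopropyl carbons resist. This would give 5-hydroxy-7-methoxy-6-{4-[4-oxo-5,7-di(propan-2-yloxy)-4H-chromen-2-yl]phenoxy}-2-[4-(propan-2-yloxy)phenyl]-4H-chromen-4-one F6. Any loss of the chelated isopropyl group of unit 2 at this stage would be harmless. A short treatment with BCl3 (CH2Cl2, 0 °C), which then has only isopropyl ethers to remove and no reason to touch a methyl ether, would come back to the route at 16.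

Further compounds
F1 | step 8 | 2-[4-(4,4,5,5-tetramethyl-1,3,2-dioxaborolan-2-yl)phenyl]-5,7-di(propan-2-yloxy)-4H-chromen-4-one | CC(C)Oc1cc2oc(-c3ccc(cc3)B3OC(C)(C)C(C)(C)O3)cc(=O)c2c(OC(C)C)c1
F2 | step 8 | {4-[4-oxo-5,7-di(propan-2-yloxy)-4H-chromen-2-yl]phenyl}boronic acid | CC(C)Oc1cc2oc(-c3ccc(cc3)B(O)O)cc(=O)c2c(OC(C)C)c1
F3 | step 3 | 1-[3-(benzyloxy)-6-hydroxy-2,4-dimethoxyphenyl]ethanone | CC(=O)c1c(O)cc(OC)c(OCc2ccccc2)c1OC
F4 | step 3 | (E)-1-[3-(benzyloxy)-6-hydroxy-2,4-dimethoxyphenyl]-3-[4-(propan-2-yloxy)phenyl]prop-2-en-1-one | O=C(/C=C/c1ccc(OC(C)C)cc1)c1c(O)cc(OC)c(OCc2ccccc2)c1OC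
F5 | step 3 | 6-(benzyloxy)-5,7-dimethoxy-2-[4-(propan-2-yloxy)phenyl]-4H-chromen-4-one | COc1cc2oc(-c3ccc(OC(C)C)cc3)cc(=O)c2c(OC)c1OCc1ccccc1
F6 | step 9 | 5-hydroxy-7-methoxy-6-{4-[4-oxo-5,7-di(propan-2-yloxy)-4H-chromen-2-yl]phenoxy}-2-[4-(propan-2-yloxy)phenyl]-4H-chromen-4-one | COc1cc2oc(-c3ccc(OC(C)C)cc3)cc(=O)c2c(O)c1Oc1ccc(-c2cc(=O)c3c(OC(C)C)cc(OC(C)C)cc3o2)cc1
A1 | direct plan | 4-hydroxy-3,5-dimethoxyphenyl N,N-diethylcarbamate | CCN(CC)C(=O)Oc1cc(OC)c(O)c(OC)c1
A2 | direct plan | 4-fluorobenzaldehyde | O=Cc1ccc(F)cc1
A3 | direct plan | 4-(4-formylphenoxy)-3,5-dimethoxyphenyl N,N-diethylcarbamate | CCN(CC)C(=O)Oc1cc(OC)c(Oc2ccc(C=O)cc2)c(OC)c1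
A4 | direct plan | 4-[4-(1,3-dioxolan-2-yl)phenoxy]-3,5-dimethoxy-2-(trimethylsilyl)phenyl trifluoromethanesulfonate | COc1cc(OS(=O)(=O)C(F)(F)F)c([Si](C)(C)C)c(OC)c1Oc1ccc(cc1)C1OCCO1
A5 | direct plan | 3-[4-(benzyloxy)phenyl]propiolic acid | OC(=O)C#Cc1ccc(OCc2ccccc2)cc1
A6 | direct plan | 4-({2-[4-(benzyloxy)phenyl]-5,7-dimethoxy-4-oxo-4H-chromen-6-yl}oxy)benzaldehyde | COc1cc2oc(-c3ccc(OCc4ccccc4)cc3)cc(=O)c2c(OC)c1Oc1ccc(C=O)cc1
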